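**Retrosynthetic overview**
- Haterumaimide J is made in the last step from an acyclic chloro-epoxy-diene hydroxy imide by a titanocene radical bicyclisation: ring A (C4–C5) and ring B (C9–C10) close in one operation, with the C2 chlorine directing C4, C5, C9 and C10.
- The acyclic precursor comes from an sp2–sp3 reductive coupling at C5–C6 of fragment A (alkenyl iodide carrying the chloride and the terminal epoxide) and fragment B (alkyl iodide carrying the finished hydroxy succinimide).
- Fragment A: (R)-epichlorohydrin, isopropenyl Grignard, acetylide; carboalumination/iodination; OH to Cl with inversion; epoxidation.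
- Fragment B: silyloxybutyne carboalumination/oxirane, oxidation, Evans syn-aldol (sets C12 and C13), ammonolysis to the imide.
- Ring order: the succinimide ring first (step 10), then rings A and B together (step 13).

Assumption: positions are given in labdane numbering (C1–C20) of the natural product, and silyl ether 14 and enantiopure epichlorohydrin are taken as commercial.

**Step 1**
Reactants: 1 (R)-epichlorohydrin; 2 isopropenylmagnesium bromide
Product: 3 (2R)-1-chloro-4-methylpent-4-en-2-ol
Conditions: CuI (10 mol %), THF, −40 → −20 °C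
Reagents that add atoms: none
Why: Copper-catalysed Grignard opening of the epoxide at its CH2 carbon (SN2) does not touch the stereocentre, so the future C2 carbinol is taken unchanged from the chiral pool.

**Step 2**
Reactants: 3 (2R)-1-chloro-4-methylpent-4-en-2-ol; 4 lithium acetylide–ethylenediamine complex
Product: 6 (4R)-6-methylhept-6-en-1-yn-4-ol, via epoxide 5 (not isolated)
Conditions: LiC≡CH·H2NCH2CH2NH2 (3 equiv), DMSO, 0 °C → rt
Reagents that add atoms: none
Why: The lithium alkoxide closes to the terminal epoxide (intramolecular Williamson reaction) and a second equivalent of acetylide opens it at CH2 (SN2), again leaving the stereocentre untouched.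

**Step 3**
Reactants: 6 (4R)-6-methylhept-6-en-1-yn-4-ol
Product: 8 (1E,4R)-1-iodo-2,6-dimethylhepta-1,6-dien-4-ol, via alkenylalane 7 (not isolated)
Conditions: AlMe3 (3 equiv), (C5H5)2ZrCl2 (0.25 equiv), CH2Cl2, 0 °C → rt; then I2, THF, −30 → 0 °C
Reagents that add atoms: trimethylaluminium C[Al](C)C; iodine II
Why: Negishi zirconium-catalysed carboalumination adds CH3 and Al syn across the terminal alkyne with CH3 on the internal carbon (the 1,1-disubstituted alkene is inert), and iodinolysis with retention gives the E iodide that fixes the C5=C10 geometry.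

**Step 4**
Reactants: 8 (1E,4R)-1-iodo-2,6-dimethylhepta-1,6-dien-4-ol
Product: 9 (1E,4S)-4-chloro-1-iodo-2,6-dimethylhepta-1,6-diene
Conditions: PPh3, N-chlorosuccinimide, THF, 0 °C → rt
Reagents that add atoms: N-chlorosuccinimide O=C1CCC(=O)N1Cl
Why: Appel-type chlorination through the alkoxyphosphonium salt is an SN2 displacement, so the alcohol is converted with inversion into the chloride that is the C2 stereocentre of the target.

**Step 5**
Reactants: 9 (1E,4S)-4-chloro-1-iodo-2,6-dimethylhepta-1,6-diene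
Product: 10 2-[(2R,4E)-2-chloro-5-iodo-4-methylpent-4-en-1-yl]-2-methyloxirane (1:1 epimers at the oxirane carbon)
Conditions: mCPBA, NaHCO3, CH2Cl2, 0 °C
Reagents that add atoms: meta-chloroperbenzoic acid OOC(=O)c1cccc(Cl)c1
Why: Prilezhaev epoxidation is chemoselective for the electron-rich 1,1-disubstituted alkene over the deactivated iodoalkene, and the unselectively formed oxirane centre does not matter because it becomes a planar radical in step 13.

**Step 6**
Reactants: 11 (4R)-4-benzyl-1,3-oxazolidin-2-one; 12 methyl 4-chloro-4-oxobutanoate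
Product: 13 methyl 4-[(4R)-4-benzyl-2-oxo-1,3-oxazolidin-3-yl]-4-oxobutanoate
Conditions: n-BuLi, THF, −78 °C; then 12, −78 → 0 °C
Reagents that add atoms: none
Why: N-acylation of the lithiated Evans oxazolidinone by the acid chloride, which reacts far faster than the methyl ester.

**Step 7**
Reactants: 14 tert-butyl(but-3-yn-1-yloxy)dimethylsilane; 15 oxirane
Product: 17 (3E)-6-{[tert-butyl(dimethyl)silyl]oxy}-4-methylhex-3-en-1-ol, via alkenylalane 16 (not isolated)
Conditions: AlMe3 (2 equiv), (C5H5)2ZrCl2 (0.25 equiv), CH2Cl2, rt; volatiles removed; n-BuLi (1 equiv), hexane/THF, −78 °C; then oxirane (3 equiv), −78 → 0 °C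
Reagents that add atoms: trimethylaluminium C[Al](C)C
Why: Negishi carboalumination sets the E trisubstituted C8=C9 alkene, and the lithium alkenylalanate made with n-BuLi opens oxirane with retention of alkene geometry to give the homoallylic alcohol.

**Step 8**
Reactants: 17 (3E)-6-{[tert-butyl(dimethyl)silyl]oxy}-4-methylhex-3-en-1-ol
Product: 18 (3E)-6-{[tert-butyl(dimethyl)silyl]oxy}-4-methylhex-3-enal
Conditions: Dess–Martin periodinane, NaHCO3, CH2Cl2, 0 °C → rt; used crude at once
Reagents that add atoms: none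
Why: Dess–Martin oxidation under buffered, near-neutral conditions gives the β,γ-unsaturated aldehyde without moving the alkene into conjugation.

**Step 9**
Reactants: 13 methyl 4-[(4R)-4-benzyl-2-oxo-1,3-oxazolidin-3-yl]-4-oxobutanoate; 18 (3E)-6-{[tert-butyl(dimethyl)silyl]oxy}-4-methylhex-3-enal
Product: 20 methyl (3R,4S,6E)-3-{[(4R)-4-benzyl-2-oxo-1,3-oxazolidin-3-yl]carbonyl}-9-{[tert-butyl(dimethyl)silyl]oxy}-4-hydroxy-7-methylnon-6-enoate, via boron enolate 19 (not isolated)
Conditions: Bu2BOTf, i-Pr2NEt, CH2Cl2, −78 → 0 °C; then 18, −78 → 0 °C; pH 7 buffer, MeOH, 30% H2O2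
Reagents that add atoms: none
Why: Evans syn-aldol reaction, in which soft enolisation occurs only at the imide α-CH2 to give the Z boron enolate and the Zimmerman–Traxler chair, shielded on one face by the benzyl group of the R auxiliary, sets C13 as R and C12 as S.

**Step 10**
Reactants: 20 methyl (3R,4S,6E)-3-{[(4R)-4-benzyl-2-oxo-1,3-oxazolidin-3-yl]carbonyl}-9-{[tert-butyl(dimethyl)silyl]oxy}-4-hydroxy-7-methylnon-6-enoate
Product: 22 (3R)-3-[(1S,3E)-1,6-dihydroxy-4-methylhex-3-en-1-yl]pyrrolidine-2,5-dione, via silyl ether imide 21 (not isolated)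
Conditions: NH3 (7 M in MeOH), 0 °C → rt; concentrate; then HCl (cat.), MeOH, 0 °C
Reagents that add atoms: ammonia N
Why: Ammonolysis turns the ester terminus (directly or through its γ-lactone) into a primary amide that acylates itself on the activated N-acyloxazolidinone carbonyl (5-exo-trig), closing the succinimide and expelling the auxiliary without touching C12 or C13, after which acid methanolysis removes the primary silyl ether.

**Step 11**
Reactants: 22 (3R)-3-[(1S,3E)-1,6-dihydroxy-4-methylhex-3-en-1-yl]pyrrolidine-2,5-dione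
Product: 23 (3R)-3-[(1S,3E)-1-hydroxy-6-iodo-4-methylhex-3-en-1-yl]pyrrolidine-2,5-dione
Conditions: I2, PPh3, imidazole, CH2Cl2, 0 °C
Reagents that add atoms: iodine II
Why: Appel (Garegg–Samuelsson) iodination is selective for the unhindered primary alcohol over the secondary alcohol next to the imide.

**Step 12**
Reactants: 10 2-[(2R,4E)-2-chloro-5-iodo-4-methylpent-4-en-1-yl]-2-methyloxirane; 23 (3R)-3-[(1S,3E)-1-hydroxy-6-iodo-4-methylhex-3-en-1-yl]pyrrolidine-2,5-dione
Product: 24 (3R)-3-[(1S,3E,7E,10R)-10-chloro-1-hydroxy-4,8-dimethyl-11-(2-methyloxiran-2-yl)undeca-3,7-dien-1-yl]pyrrolidine-2,5-dione (both oxirane epimers)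
Conditions: NiBr2(MeOCH2CH2OMe) (10 mol %), 4,4′-di-tert-butyl-2,2′-bipyridine (12 mol %), Mn powder (2 equiv), N,N-dimethylacetamide, rt; 10 used in 1.3 equiv
Reagents that add atoms: none
Why: Nickel-catalysed reductive cross-electrophile coupling joins the alkenyl iodide (oxidative addition to low-valent nickel with retention of E geometry) to the radical from the primary alkyl iodide, and this reaction class tolerates free OH and N–H groups and leaves the unactivated secondary chloride alone.

**Step 13**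
Reactants: 24 (3R)-3-[(1S,3E,7E,10R)-10-chloro-1-hydroxy-4,8-dimethyl-11-(2-methyloxiran-2-yl)undeca-3,7-dien-1-yl]pyrrolidine-2,5-dione
Product: 27 haterumaimide J, via silyl ether 25 (not isolated), via bis-silyl ether 26 (not isolated)
Conditions: Me3SiCl (4 equiv), 2,4,6-collidine (7 equiv), THF, rt, 1 h; then (C5H5)2TiCl2 (0.3 equiv), Mn dust (8 equiv), THF, rt, slow addition; 1 M aq HCl work-up
Reagents that add atoms: none
Why: Titanocene-catalysed radical epoxypolyene cyclisation (Nugent–RajanBabu epoxide opening), in which (C5H5)2TiCl opens either oxirane epimer to the same planar tertiary C4 radical, which closes ring A and then ring B by two 6-endo-trig additions through a chair–chair array that keeps the C2 chlorine equatorial (an axial Cl would clash with the axial groups on C4 and C10) and the bulky CH2O[Ti] group equatorial, so that C4, C5, C10 and C9 are set with a trans ring fusion and an equatorial side chain, and the tertiary C8 radical then gives up a C17 hydrogen to trivalent titanium to leave the exocyclic alkene.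

**Compound list**
1 | (R)-epichlorohydrin, (2R)-2-(chloromethyl)oxirane | ClC[C@H]1CO1 | starting material
2 | isopropenylmagnesium bromide | CC(=C)[Mg]Br | starting material
3 | (2R)-1-chloro-4-methylpent-4-en-2-ol | C=C(C)C[C@@H](O)CCl | intermediate
4 | lithium acetylide–ethylenediamine complex | [Li]C#C.NCCN | starting material
5 | (2R)-2-(2-methylprop-2-en-1-yl)oxirane | C=C(C)C[C@@H]1CO1 | intermediate
6 | (4R)-6-methylhept-6-en-1-yn-4-ol | C=C(C)C[C@@H](O)CC#C | intermediate
7 | dimethyl[(1E,4R)-4-[(dimethylalumanyl)oxy]-2,6-dimethylhepta-1,6-dien-1-yl]alumane | C=C(C)C[C@@H](O[Al](C)C)C/C(C)=C/[Al](C)C | intermediate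
8 | (1E,4R)-1-iodo-2,6-dimethylhepta-1,6-dien-4-ol | C=C(C)C[C@@H](O)C/C(C)=C/I | intermediate
9 | (1E,4S)-4-chloro-1-iodo-2,6-dimethylhepta-1,6-diene | C=C(C)C[C@H](Cl)C/C(C)=C/I | intermediate
10 | 2-[(2R,4E)-2-chloro-5-iodo-4-methylpent-4-en-1-yl]-2-methyloxirane, both epimers at the oxirane carbon | CC1(CO1)C[C@H](Cl)C/C(C)=C/I | intermediate
11 | (4R)-4-benzyl-1,3-oxazolidin-2-one | O=C1N[C@H](Cc2ccccc2)CO1 | starting material
12 | methyl 4-chloro-4-oxobutanoate | COC(=O)CCC(Cl)=O | starting material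
13 | methyl 4-[(4R)-4-benzyl-2-oxo-1,3-oxazolidin-3-yl]-4-oxobutanoate | COC(=O)CCC(=O)N1[C@H](Cc2ccccc2)COC1=O | intermediate
14 | tert-butyl(but-3-yn-1-yloxy)dimethylsilane | C#CCCO[Si](C)(C)C(C)(C)C | starting material
15 | oxirane | C1CO1 | starting material
16 | [(1E)-4-{[tert-butyl(dimethyl)silyl]oxy}-2-methylbut-1-en-1-yl]dimethylalumane | C[Al](C)/C=C(\C)CCO[Si](C)(C)C(C)(C)C | intermediate
17 | (3E)-6-{[tert-butyl(dimethyl)silyl]oxy}-4-methylhex-3-en-1-ol | CC(C)(C)[Si](C)(C)OCC/C(C)=C/CCO | intermediate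
18 | (3E)-6-{[tert-butyl(dimethyl)silyl]oxy}-4-methylhex-3-enal | CC(C)(C)[Si](C)(C)OCC/C(C)=C/CC=O | intermediate
19 | dibutylboron (Z)-enolate of 13, methyl (3Z)-4-[(4R)-4-benzyl-2-oxo-1,3-oxazolidin-3-yl]-4-[(dibutylboranyl)oxy]but-3-enoate | CCCCB(CCCC)O/C(=C\CC(=O)OC)N1[C@H](Cc2ccccc2)COC1=O | intermediate
20 | methyl (3R,4S,6E)-3-{[(4R)-4-benzyl-2-oxo-1,3-oxazolidin-3-yl]carbonyl}-9-{[tert-butyl(dimethyl)silyl]oxy}-4-hydroxy-7-methylnon-6-enoate | CC(C)(C)[Si](C)(C)OCC/C(C)=C/C[C@H](O)[C@H](C(=O)N1[C@H](Cc2ccccc2)COC1=O)CC(=O)OC | intermediate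
21 | (3R)-3-[(1S,3E)-6-{[tert-butyl(dimethyl)silyl]oxy}-1-hydroxy-4-methylhex-3-en-1-yl]pyrrolidine-2,5-dione | CC(C)(C)[Si](C)(C)OCC/C(C)=C/C[C@H](O)[C@H]1CC(=O)NC1=O | intermediate
22 | (3R)-3-[(1S,3E)-1,6-dihydroxy-4-methylhex-3-en-1-yl]pyrrolidine-2,5-dione | OCC/C(C)=C/C[C@H](O)[C@H]1CC(=O)NC1=O | intermediate
23 | (3R)-3-[(1S,3E)-1-hydroxy-6-iodo-4-methylhex-3-en-1-yl]pyrrolidine-2,5-dione | ICC/C(C)=C/C[C@H](O)[C@H]1CC(=O)NC1=O | intermediate
24 | (3R)-3-[(1S,3E,7E,10R)-10-chloro-1-hydroxy-4,8-dimethyl-11-(2-methyloxiran-2-yl)undeca-3,7-dien-1-yl]pyrrolidine-2,5-dione, both oxirane epimers | CC1(CO1)C[C@H](Cl)C/C(C)=C/CC/C(C)=C/C[C@H](O)[C@H]2CC(=O)NC2=O | intermediate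
25 | 12-O-trimethylsilyl ether of 24 | CC1(CO1)C[C@H](Cl)C/C(C)=C/CC/C(C)=C/C[C@H](O[Si](C)(C)C)[C@H]2CC(=O)NC2=O | intermediate
26 | 12,18-bis-O-trimethylsilyl ether of haterumaimide J | C=C1CC[C@H]2[C@](C)(CO[Si](C)(C)C)C[C@H](Cl)C[C@]2(C)[C@H]1C[C@H](O[Si](C)(C)C)[C@H]1CC(=O)NC1=O | intermediate
27 | haterumaimide J, (3R)-3-{(1S)-2-[(1S,4aR,5R,7R,8aR)-7-chloro-5-(hydroxymethyl)-5,8a-dimethyl-2-methylidenedecahydronaphthalen-1-yl]-1-hydroxyethyl}pyrrolidine-2,5-dione | C=C1CC[C@H]2[C@](C)(CO)C[C@H](Cl)C[C@]2(C)[C@H]1C[C@H](O)[C@H]1CC(=O)NC1=O | target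

**Step count and risks**
Total steps: 13. Longest linear sequence: 7 (steps 7–13 from 14, or steps 1–5, 12 and 13 from 1).

The three steps most likely to fail are 13, 12 and 10.

Step 13 (radical bicyclisation of the unprotected hydroxy imide). The risks are hydrogen transfer to the C8 radical from the protic groups, a stalled monocycle, and imperfect C4 selectivity. The fallback changes the order of events so that the cyclisation substrate has no acidic hydrogen; it sets out from 20 and comes back at 27. Aldol adduct 20 is desilylated and lactonised with camphorsulfonic acid (MeOH, then toluene, 50 °C) to the lactone alcohol F1. F1 is converted with I2, PPh3 and imidazole into the lactone iodide F2. F2 is joined to 10 under the nickel conditions of step 12 to give the lactone epoxide F3. F3 is cyclised with stoichiometric (C5H5)2TiCl (from (C5H5)2TiCl2 and Mn, THF, aqueous work-up) to the bicyclic lactone F4. Only then is NH3 in MeOH applied; it opens the lactone and closes the imide with loss of the auxiliary to give 27.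

Step 12 (nickel reductive coupling in the presence of the epoxide, OH and N–H). The risks are homodimers and iodide opening of the epoxide. The fallback replaces the radical cross-electrophile coupling by a palladium-catalysed Negishi coupling of a preformed organozinc; it sets out from 23 and comes back at 24. Iodide 23 is silylated on O and N with N,O-bis(trimethylsilyl)acetamide (THF, rt) to the bis(trimethylsilyl) iodide F5. Zinc insertion (Zn dust, LiCl, THF, 40 °C) gives the alkylzinc iodide F6. F6 is coupled with 10 (Pd(OAc)2, SPhos, THF, rt) to the bis(trimethylsilyl) coupling product F7. Aqueous citric acid work-up removes both silyl groups and gives 24.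

Step 10 (one-pot ammonolysis, imide closure and desilylation). The risks are attack of ammonia on the ring carbonyl of the auxiliary and retro-aldol cleavage. The fallback removes the auxiliary hydrolytically and builds the imide from the lactone; it sets out from 20 and comes back at 21, which is carried to 22 by the acid methanolysis of step 10. LiOH/H2O2 (THF/H2O, 0 °C, then mild acidification) gives the lactone acid F8. Carbonyldiimidazole converts F8 into the acyl imidazolide F9, and NH3 gives the lactone amide F10. KOt-Bu (1 equiv, THF, 0 °C, then AcOH) makes the amide nitrogen attack the lactone carbonyl and delivers the hydroxy imide 21.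

**Further compounds**
F1 | step 13 | (4R)-4-benzyl-3-{[(2S,3R)-2-[(2E)-5-hydroxy-3-methylpent-2-en-1-yl]-5-oxooxolan-3-yl]carbonyl}-1,3-oxazolidin-2-one | OCC/C(C)=C/C[C@@H]1OC(=O)C[C@H]1C(=O)N2[C@H](Cc3ccccc3)COC2=O
F2 | step 13 | (4R)-4-benzyl-3-{[(2S,3R)-2-[(2E)-5-iodo-3-methylpent-2-en-1-yl]-5-oxooxolan-3-yl]carbonyl}-1,3-oxazolidin-2-one | ICC/C(C)=C/C[C@@H]1OC(=O)C[C@H]1C(=O)N2[C@H](Cc3ccccc3)COC2=O
F3 | step 13 | (4R)-4-benzyl-3-{[(2S,3R)-2-[(2E,6E,9R)-9-chloro-3,7-dimethyl-10-(2-methyloxiran-2-yl)deca-2,6-dien-1-yl]-5-oxooxolan-3-yl]carbonyl}-1,3-oxazolidin-2-one, both oxirane epimers | CC1(CO1)C[C@H](Cl)C/C(C)=C/CC/C(C)=C/C[C@@H]2OC(=O)C[C@H]2C(=O)N3[C@H](Cc4ccccc4)COC3=O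
F4 | step 13 | bicyclic lactone: haterumaimide J skeleton with O-12 and C-15 joined as the γ-lactone and C-16 bound to N of (4R)-4-benzyl-1,3-oxazolidin-2-one, 18-OH free | C=C1CC[C@H]2[C@](C)(CO)C[C@H](Cl)C[C@]2(C)[C@H]1C[C@@H]3OC(=O)C[C@H]3C(=O)N4[C@H](Cc5ccccc5)COC4=O
F5 | step 12 | (3R)-3-[(1S,3E)-6-iodo-4-methyl-1-[(trimethylsilyl)oxy]hex-3-en-1-yl]-1-(trimethylsilyl)pyrrolidine-2,5-dione | ICC/C(C)=C/C[C@H](O[Si](C)(C)C)[C@H]1CC(=O)N([Si](C)(C)C)C1=O
F6 | step 12 | alkylzinc iodide of F5, {(3E,6S)-6-[(3R)-2,5-dioxo-1-(trimethylsilyl)pyrrolidin-3-yl]-3-methyl-6-[(trimethylsilyl)oxy]hex-3-en-1-yl}zinc iodide | I[Zn]CC/C(C)=C/C[C@H](O[Si](C)(C)C)[C@H]1CC(=O)N([Si](C)(C)C)C1=O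
F7 | step 12 | N,12-O-bis(trimethylsilyl) derivative of 24 | CC1(CO1)C[C@H](Cl)C/C(C)=C/CC/C(C)=C/C[C@H](O[Si](C)(C)C)[C@H]2CC(=O)N([Si](C)(C)C)C2=O
F8 | step 10 | (2S,3R)-2-[(2E)-5-{[tert-butyl(dimethyl)silyl]oxy}-3-methylpent-2-en-1-yl]-5-oxooxolane-3-carboxylic acid | CC(C)(C)[Si](C)(C)OCC/C(C)=C/C[C@@H]1OC(=O)C[C@H]1C(O)=O
F9 | step 10 | acyl imidazolide of F8, (4R,5S)-5-[(2E)-5-{[tert-butyl(dimethyl)silyl]oxy}-3-methylpent-2-en-1-yl]-4-(1H-imidazol-1-ylcarbonyl)oxolan-2-one | CC(C)(C)[Si](C)(C)OCC/C(C)=C/C[C@@H]1OC(=O)C[C@H]1C(=O)n1ccnc1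
F10 | step 10 | (2S,3R)-2-[(2E)-5-{[tert-butyl(dimethyl)silyl]oxy}-3-methylpent-2-en-1-yl]-5-oxooxolane-3-carboxamide | CC(C)(C)[Si](C)(C)OCC/C(C)=C/C[C@@H]1OC(=O)C[C@H]1C(N)=O
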